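Ring B is grown on the finished chromone (rings A and C) instead of being brought in as an arene. Its C3'-OH, C4'-OMe, C5'-OMe pattern is that of the mono-methyl enol ether of a symmetric 2-methoxycyclohexane-1,3-dione joined through C1' to chromone C2, so either carbonyl can be O-methylated with the same result. The key step builds this ring in one pot: methyl 4-methoxy-3-oxobutanoate adds to a chromon-2-ylmethylidene malonate (C1'–C2'), then its methoxy-bearing carbon acylates on a malonate ester (C4'–C5'). The precursor is 6,7,8-trimethoxychromone bearing CH=C(CO2Me)2 at C2. Decarboxylation, O-methylation and dehydrogenation then deliver the phenol.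

Key step: step 5

Remark: compounds 1, 4, 8 and 10 are taken as purchased. The target is achiral. Compounds 11–15 carry only stereocentres that vanish on aromatization, so they are used as racemates or epimer/enol mixtures and drawn without stereodescriptors.

Step 1
Reactants: 1 2,3,4-trimethoxyphenol
Product: 3 1-(2-hydroxy-3,4,5-trimethoxyphenyl)ethan-1-one, via 2,3,4-trimethoxyphenyl acetate 2 (not isolated)
Conditions: BF3·OEt2 (3 equiv), AcOH, 90 °C; then H2O
Reagents that add atoms: acetic acid, CC(=O)O
Why: One-pot O-acetylation and Fries rearrangement, in which boron bound to the phenol oxygen returns the acetyl group to C6, the only free position ortho to that oxygen (the para position carries OMe), and the chelated ortho-hydroxy ketone is the thermodynamic product.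

Step 2
Reactants: 3 1-(2-hydroxy-3,4,5-trimethoxyphenyl)ethan-1-one; 4 ethyl 2,2-diethoxyacetate
Product: 5 4,4-diethoxy-1-(2-hydroxy-3,4,5-trimethoxyphenyl)butane-1,3-dione
Conditions: NaH (3.5 equiv), THF, 0 °C → 65 °C; AcOH quench
Reagents that add atoms: none
Why: Crossed Claisen condensation in which the phenoxide–enolate dianion of 3 acylates on the ester of 4, an ester whose hindered α-hydrogen keeps it from self-condensing, and formation of the 1,3-diketonate makes the step irreversible.

Step 3
Reactants: 5 4,4-diethoxy-1-(2-hydroxy-3,4,5-trimethoxyphenyl)butane-1,3-dione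
Product: 7 6,7,8-trimethoxy-4-oxo-4H-chromene-2-carbaldehyde, via 2-(diethoxymethyl)-6,7,8-trimethoxy-4H-chromen-4-one 6 (not isolated)
Conditions: AcOH, 2 M aq. H2SO4, 100 °C
Reagents that add atoms: water, O
Why: Acid-catalysed cyclodehydration of an ortho-hydroxyaryl 1,3-diketone to the 4H-chromen-4-one (the closure that ends a Baker–Venkataraman flavone synthesis), with hydrolysis of the diethyl acetal in the same aqueous acid, to which the pyranone and the aryl methyl ethers are stable.

Step 4
Reactants: 7 6,7,8-trimethoxy-4-oxo-4H-chromene-2-carbaldehyde; 8 dimethyl malonate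
Product: 9 dimethyl 2-[(6,7,8-trimethoxy-4-oxo-4H-chromen-2-yl)methylidene]propanedioate
Conditions: TiCl4 (2 equiv), pyridine (4 equiv), THF, 0 °C → rt
Reagents that add atoms: none
Why: Knoevenagel condensation in its TiCl4–pyridine variant, which runs at or below room temperature without a nucleophilic secondary amine and so should spare the pyranone ring of this very electrophilic aldehyde; no alkene geometry arises because the two ester groups are identical.

Step 5
Reactants: 9 dimethyl 2-[(6,7,8-trimethoxy-4-oxo-4H-chromen-2-yl)methylidene]propanedioate; 10 methyl 4-methoxy-3-oxobutanoate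
Product: 12 dimethyl 5-methoxy-4,6-dioxo-2-(6,7,8-trimethoxy-4-oxo-4H-chromen-2-yl)cyclohexane-1,3-dicarboxylate (epimer mixture), via Michael adduct 11 (not isolated)
Conditions: DBU (0.1 equiv), THF, 0 °C → rt; then t-BuOK (1.1 equiv), t-BuOH/THF, rt → 55 °C; cold 1 M HCl
Reagents that add atoms: none
Why: Michael–Claisen [3+3] annulation: DBU generates the C2 enolate of 10, which adds to the exocyclic carbon of 9 (C1'–C2') to give the malonate-stabilised adduct 11, and under t-BuOK a small equilibrium share of the enolate at the methoxy-bearing C4 of the keto ester then attacks one malonate ester carbonyl (C4'–C5') and expels methoxide. The closest known reaction is the classical synthesis of 5-substituted cyclohexane-1,3-diones from acetoacetates and alkylidene malonates or cinnamates. Ring B closes as a six-membered carbocycle by a 6-exo-trig Dieckmann-type acylation, the only C-acylation that avoids a four-membered ring, and deprotonation of the acidic 2-methoxy-1,3-dione formed makes closure irreversible and should drain any O-acylated dihydropyranone back through the open form. The four sp3 centres created are epimerisable and uncontrolled, and since none survives to the target no stereocontrol is needed. The selectivity required is attack at the exocyclic carbon and not at chromone C2, which the two ester groups secure by making that carbon the most electrophilic site, while non-nucleophilic bases avoid opening the pyranone. Only a slight excess of t-BuOK is used so that the malonate terminus is not held wholly as its unreactive enolate, and the methoxy group raises the acidity of the carbon that must act as nucleophile.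

Step 6
Reactants: 12 dimethyl 5-methoxy-4,6-dioxo-2-(6,7,8-trimethoxy-4-oxo-4H-chromen-2-yl)cyclohexane-1,3-dicarboxylate
Product: 14 2-methoxy-5-(6,7,8-trimethoxy-4-oxo-4H-chromen-2-yl)cyclohexane-1,3-dione, via diacid 13 (not isolated)
Conditions: AcOH, 3 M aq. HCl, 95 °C
Reagents that add atoms: none
Why: Acid-catalysed hydrolysis of the two β-keto esters followed by thermal decarboxylation of the β-keto acids, which collapses all epimerisable centres to the symmetric dione; acid is chosen over hydroxide because the pyranone opens in hot alkali but is stable in acid.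

Step 7
Reactants: 14 2-methoxy-5-(6,7,8-trimethoxy-4-oxo-4H-chromen-2-yl)cyclohexane-1,3-dione
Product: 15 2,3-dimethoxy-5-(6,7,8-trimethoxy-4-oxo-4H-chromen-2-yl)cyclohex-2-en-1-one (racemic)
Conditions: HC(OMe)3, MeOH, p-TsOH (cat.), 50 °C
Reagents that add atoms: trimethyl orthoformate, COC(OC)OC; methanol, CO
Why: Acid-catalysed enol etherification of a cyclic 1,3-dione (vinylogous esterification) driven by the orthoformate as water scavenger; the dione is symmetric about its C1'–C4' axis, so either carbonyl gives the same enol ether, and the vinylogous ester formed should not react further.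

Step 8
Reactants: 15 2,3-dimethoxy-5-(6,7,8-trimethoxy-4-oxo-4H-chromen-2-yl)cyclohex-2-en-1-one
Product: 16 2-(3-hydroxy-4,5-dimethoxyphenyl)-6,7,8-trimethoxy-4H-chromen-4-one
Conditions: Pd(OCOCF3)2 (5 mol%), 2-(dimethylamino)pyridine (10 mol%), p-TsOH (20 mol%), O2 (1 atm), DMSO, 80 °C
Reagents that add atoms: none
Why: Palladium-catalysed aerobic dehydrogenation of a cyclohexenone to a phenol, in which a divalent palladium enolate at C6 loses the C5 hydrogen by β-hydride elimination, the cross-conjugated dienone tautomerises irreversibly to the arene and O2 reoxidises zerovalent palladium, so that the last stereocentre disappears and the untouched carbonyl becomes the C3' hydroxyl.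

Compound list
1 | 2,3,4-trimethoxyphenol | COc1ccc(O)c(OC)c1OC | starting material
2 | 2,3,4-trimethoxyphenyl acetate (not isolated) | CC(=O)Oc1ccc(OC)c(OC)c1OC | intermediate
3 | 1-(2-hydroxy-3,4,5-trimethoxyphenyl)ethan-1-one | CC(=O)c1cc(OC)c(OC)c(OC)c1O | intermediate
4 | ethyl 2,2-diethoxyacetate | CCOC(=O)C(OCC)OCC | starting material
5 | 4,4-diethoxy-1-(2-hydroxy-3,4,5-trimethoxyphenyl)butane-1,3-dione | CCOC(OCC)C(=O)CC(=O)c1cc(OC)c(OC)c(OC)c1O | intermediate
6 | 2-(diethoxymethyl)-6,7,8-trimethoxy-4H-chromen-4-one (not isolated) | CCOC(OCC)c1cc(=O)c2cc(OC)c(OC)c(OC)c2o1 | intermediate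
7 | 6,7,8-trimethoxy-4-oxo-4H-chromene-2-carbaldehyde | O=Cc1cc(=O)c2cc(OC)c(OC)c(OC)c2o1 | intermediate
8 | dimethyl malonate | COC(=O)CC(=O)OC | starting material
9 | dimethyl 2-[(6,7,8-trimethoxy-4-oxo-4H-chromen-2-yl)methylidene]propanedioate | COC(=O)C(=Cc1cc(=O)c2cc(OC)c(OC)c(OC)c2o1)C(=O)OC | intermediate
10 | methyl 4-methoxy-3-oxobutanoate | COCC(=O)CC(=O)OC | starting material
11 | trimethyl 5-methoxy-4-oxo-2-(6,7,8-trimethoxy-4-oxo-4H-chromen-2-yl)pentane-1,1,3-tricarboxylate (diastereomer mixture, not isolated) | COCC(=O)C(C(=O)OC)C(c1cc(=O)c2cc(OC)c(OC)c(OC)c2o1)C(C(=O)OC)C(=O)OC | intermediate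
12 | dimethyl 5-methoxy-4,6-dioxo-2-(6,7,8-trimethoxy-4-oxo-4H-chromen-2-yl)cyclohexane-1,3-dicarboxylate (mixture of epimers and enol tautomers) | COC(=O)C1C(c2cc(=O)c3cc(OC)c(OC)c(OC)c3o2)C(C(=O)OC)C(=O)C(OC)C1=O | intermediate
13 | 5-methoxy-4,6-dioxo-2-(6,7,8-trimethoxy-4-oxo-4H-chromen-2-yl)cyclohexane-1,3-dicarboxylic acid (not isolated) | OC(=O)C1C(c2cc(=O)c3cc(OC)c(OC)c(OC)c3o2)C(C(=O)O)C(=O)C(OC)C1=O | intermediate
14 | 2-methoxy-5-(6,7,8-trimethoxy-4-oxo-4H-chromen-2-yl)cyclohexane-1,3-dione (largely enolised) | COC1C(=O)CC(CC1=O)c1cc(=O)c2cc(OC)c(OC)c(OC)c2o1 | intermediate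
15 | 2,3-dimethoxy-5-(6,7,8-trimethoxy-4-oxo-4H-chromen-2-yl)cyclohex-2-en-1-one (racemic) | COC1=C(OC)C(=O)CC(C1)c1cc(=O)c2cc(OC)c(OC)c(OC)c2o1 | intermediate
16 | 2-(3-hydroxy-4,5-dimethoxyphenyl)-6,7,8-trimethoxy-4H-chromen-4-one | COc1cc(-c2cc(=O)c3cc(OC)c(OC)c(OC)c3o2)cc(O)c1OC | target

Total step count: 8
Longest linear sequence: 8 steps (1 → 16)

Steps most likely to fail

Step 5. At the temperature needed for closure the open-chain adduct may revert by retro-Michael cleavage or exchange partners. Closure may also stall if the malonate terminus sits as its enolate, and alkoxide may attack the pyranone. The fallback sets out from aldehyde 7 and rejoins the route at 12, joining the same three components in the opposite order. Aldehyde 7 is condensed with keto ester 10 (TiCl4, pyridine, THF, 0 °C) to methyl 4-methoxy-3-oxo-2-[(6,7,8-trimethoxy-4-oxo-4H-chromen-2-yl)methylidene]butanoate F1. Dimethyl malonate 8, a donor with a single nucleophilic site, is then added (catalytic NaOMe, MeOH, 0 °C) to give the same adduct 11. Here 11 is isolated and closed under equilibrating conditions (NaOMe, 1.1 equiv, MeOH, reflux) to 12.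

Step 8. Palladation next to a vinylogous ester may be slow. The water formed, together with the acid co-catalyst, may hydrolyse the enol ether, and the catalyst may aggregate before conversion is complete. The fallback sets out from 15 and rejoins at 16 by a stoichiometric selenium sequence. Kinetic deprotonation (LiN(SiMe3)2, THF, −78 °C) and trapping with PhSeCl should give 2,3-dimethoxy-6-(phenylselanyl)-5-(6,7,8-trimethoxy-4-oxo-4H-chromen-2-yl)cyclohex-2-en-1-one F2, with selenium trans to the chromone and hence cis to the C5 hydrogen. Oxidation (H2O2, pyridine, CH2Cl2, 0 °C) gives the selenoxide 2,3-dimethoxy-6-(phenylseleninyl)-5-(6,7,8-trimethoxy-4-oxo-4H-chromen-2-yl)cyclohex-2-en-1-one F3. Its syn-elimination gives 2,3-dimethoxy-5-(6,7,8-trimethoxy-4-oxo-4H-chromen-2-yl)cyclohexa-2,5-dien-1-one F4, which should tautomerise at once to 16. Selenation at the chromone-activated C5 instead would also eliminate into the ring and lead to the same phenol.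

Step 4. A second malonate may add to the very electrophilic product, or nucleophiles may add to the pyranone or the new alkene during condensation and aqueous work-up. The fallback sets out from 7 and 8 and rejoins at 9, separating carbon–carbon bond formation from dehydration. Titanium enolate aldol addition (TiCl4, Et3N, CH2Cl2, −78 °C, cold quench) should give dimethyl 2-[hydroxy(6,7,8-trimethoxy-4-oxo-4H-chromen-2-yl)methyl]propanedioate F5. Treatment with MsCl and Et3N (CH2Cl2, 0 °C) forms dimethyl 2-[(methanesulfonyloxy)(6,7,8-trimethoxy-4-oxo-4H-chromen-2-yl)methyl]propanedioate F6, which undergoes E1cB elimination in the same flask to 9 with no free malonate present.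

Further compounds
F1 | step 5 | methyl 4-methoxy-3-oxo-2-[(6,7,8-trimethoxy-4-oxo-4H-chromen-2-yl)methylidene]butanoate (E/Z mixture) | COCC(=O)C(=Cc1cc(=O)c2cc(OC)c(OC)c(OC)c2o1)C(=O)OC
F2 | step 8 | 2,3-dimethoxy-6-(phenylselanyl)-5-(6,7,8-trimethoxy-4-oxo-4H-chromen-2-yl)cyclohex-2-en-1-one (racemic, trans) | COC1=C(OC)C(=O)C([Se]c2ccccc2)C(C1)c1cc(=O)c2cc(OC)c(OC)c(OC)c2o1
F3 | step 8 | 2,3-dimethoxy-6-(phenylseleninyl)-5-(6,7,8-trimethoxy-4-oxo-4H-chromen-2-yl)cyclohex-2-en-1-one | COC1=C(OC)C(=O)C([Se](=O)c2ccccc2)C(C1)c1cc(=O)c2cc(OC)c(OC)c(OC)c2o1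
F4 | step 8 | 2,3-dimethoxy-5-(6,7,8-trimethoxy-4-oxo-4H-chromen-2-yl)cyclohexa-2,5-dien-1-one | COC1=C(OC)C(=O)C=C(C1)c1cc(=O)c2cc(OC)c(OC)c(OC)c2o1
F5 | step 4 | dimethyl 2-[hydroxy(6,7,8-trimethoxy-4-oxo-4H-chromen-2-yl)methyl]propanedioate (racemic) | COC(=O)C(C(O)c1cc(=O)c2cc(OC)c(OC)c(OC)c2o1)C(=O)OC
F6 | step 4 | dimethyl 2-[(methanesulfonyloxy)(6,7,8-trimethoxy-4-oxo-4H-chromen-2-yl)methyl]propanedioate (racemic) | COC(=O)C(C(OS(C)(=O)=O)c1cc(=O)c2cc(OC)c(OC)c(OC)c2o1)C(=O)OC
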